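**Plan**

- Retrosynthesis: the three O‑benzyl bonds and the C5 O‑methyl bond of flavone 1 are cut first. Ring C of flavone 2 is then cut at C4–C4a, C4–C3 and O1–C2, giving iodophenol 16, CO and aryl alkyne 14.
- Alkyne 14 is cut at the alkyne–aryl bond, at O1–C2 and C3–C(aroyl) of its own pyranone, at the acetyl–aryl bond and at the diaryl ether C–O bond, leading back to phenol 4 and 4‑bromophenylboronic acid.
- Forward: the diaryl ether is made first, then ring C of flavone 1 on the acetylated ring A, then the ethynyl group, then ring C of flavone 2 by three‑component carbonylative annulation, then cleavage of four ethers.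
- Enabling feature: ring C of flavone 2 is a carbonyl carbon C4 bonded to aryl carbon C4a and to the C3–C2 pair, with O1 on the neighbouring aryl carbon C8a and the bridge ring on C2. A 2‑iodophenol, CO and an arylacetylene supply exactly these atoms.
- The target has no stereocentre. The one regiochemical question, which ring A oxygen of flavone 1 becomes O1, is settled by a methyl ether on the later C5 oxygen and a benzyl ether on the later O1 oxygen, told apart in step 5.

Key step: step 11

Assumption: 3,5‑bis(benzyloxy)phenol (15) is taken as a catalogue compound; partial benzylation of phloroglucinol would supply it otherwise.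

**Step 1**
Reactants: 1 2,6‑dihydroxy‑4‑methoxybenzaldehyde
Product: 2 2,6‑bis(benzyloxy)‑4‑methoxybenzaldehyde
Conditions: BnBr (2.4 equiv), K2CO3, DMF, 60 °C
Reagents that add atoms: benzyl bromide, BrCc1ccccc1
Why: Williamson ether synthesis in warm DMF should alkylate both hydrogen‑bonded phenols and give a symmetric bis‑ether in which the methyl ether marks the later C5 oxygen of flavone 1.

**Step 2**
Reactants: 2 2,6‑bis(benzyloxy)‑4‑methoxybenzaldehyde
Product: 4 2,6‑bis(benzyloxy)‑4‑methoxyphenol, via aryl formate 3 (not isolated)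
Conditions: mCPBA, CH2Cl2, 0 °C to rt; aq. NaHCO3 wash; then K2CO3 (cat.), MeOH, rt
Reagents that add atoms: mCPBA, OOC(=O)c1cccc(Cl)c1
Why: Baeyer–Villiger (Dakin‑type) oxidation, in which the electron‑rich trioxygenated aryl group migrates in preference to hydride, should give formate 3, and methanolysis only after the peracid is washed out keeps the oxidation‑prone phenol away from the oxidant.

**Step 3**
Reactants: 4 2,6‑bis(benzyloxy)‑4‑methoxyphenol; 5 4‑bromophenylboronic acid
Product: 6 1,3‑bis(benzyloxy)‑2‑(4‑bromophenoxy)‑5‑methoxybenzene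
Conditions: Cu(OAc)2 (1 equiv, reoxidised by air), pyridine, 4 Å MS, CH2Cl2, open to air, rt
Reagents that add atoms: none
Why: Chan–Lam–Evans coupling (aryl transfer from boron to divalent copper, phenoxide binding, C–O reductive elimination from trivalent copper) runs at room temperature, tolerates a phenol with two ortho substituents and leaves the aryl bromide untouched.

**Step 4**
Reactants: 6 1,3‑bis(benzyloxy)‑2‑(4‑bromophenoxy)‑5‑methoxybenzene
Product: 7 1‑[2,4‑bis(benzyloxy)‑3‑(4‑bromophenoxy)‑6‑methoxyphenyl]ethan‑1‑one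
Conditions: AcOH, (CF3CO)2O, CH2Cl2, 0 °C to rt
Reagents that add atoms: acetic acid, CC(O)=O
Why: Friedel–Crafts acylation by the mixed anhydride needs no metal Lewis acid, so the benzyl ethers should survive, and it should give one ketone because the phloroglucinol‑type ring is far more nucleophilic than the bromophenoxy ring and its two free positions are equivalent.

**Step 5**
Reactants: 7 1‑[2,4‑bis(benzyloxy)‑3‑(4‑bromophenoxy)‑6‑methoxyphenyl]ethan‑1‑one
Product: 8 1‑[4‑(benzyloxy)‑3‑(4‑bromophenoxy)‑2‑hydroxy‑6‑methoxyphenyl]ethan‑1‑one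
Conditions: MgBr2·OEt2 (3 equiv), toluene/Et2O, rt to 50 °C
Reagents that add atoms: none
Why: In this chelation‑controlled ortho‑debenzylation, magnesium bridges the ketone oxygen and the flanking benzyloxy oxygen and bromide attacks the benzylic carbon much faster than the methyl of the other ortho ether, while the unchelated para benzyl ether is left alone, so the oxygen next to the aryloxy group is freed to become O1.

**Step 6**
Reactants: 8 1‑[4‑(benzyloxy)‑3‑(4‑bromophenoxy)‑2‑hydroxy‑6‑methoxyphenyl]ethan‑1‑one; 9 4‑methoxybenzoyl chloride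
Product: 10 1‑[4‑(benzyloxy)‑3‑(4‑bromophenoxy)‑2‑hydroxy‑6‑methoxyphenyl]‑3‑(4‑methoxyphenyl)propane‑1,3‑dione
Conditions: LiN(SiMe3)2 (3.3 equiv), THF, −78 °C; then 9, −78 °C to rt; aq. NH4Cl
Reagents that add atoms: none
Why: This one‑flask Baker–Venkataraman variant forms the phenoxide/enolate dianion with excess amide base, and aroylation at carbon (or at oxygen followed by acyl shift in situ) should give the 1,3‑diketone without touching the aryl bromide.

**Step 7**
Reactants: 10 1‑[4‑(benzyloxy)‑3‑(4‑bromophenoxy)‑2‑hydroxy‑6‑methoxyphenyl]‑3‑(4‑methoxyphenyl)propane‑1,3‑dione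
Product: 11 7‑(benzyloxy)‑8‑(4‑bromophenoxy)‑5‑methoxy‑2‑(4‑methoxyphenyl)‑4H‑chromen‑4‑one
Conditions: AcOH, H2SO4 (cat.), 90 °C
Reagents that add atoms: none
Why: Acid‑catalysed cyclodehydration adds the only free phenol to the distal carbonyl and loses water, and because the other ortho oxygen is a methyl ether only the 8‑aryloxy flavone can form.

**Step 8**
Reactants: 11 7‑(benzyloxy)‑8‑(4‑bromophenoxy)‑5‑methoxy‑2‑(4‑methoxyphenyl)‑4H‑chromen‑4‑one; 12 ethynyltrimethylsilane
Product: 13 7‑(benzyloxy)‑5‑methoxy‑2‑(4‑methoxyphenyl)‑8‑{4‑[(trimethylsilyl)ethynyl]phenoxy}‑4H‑chromen‑4‑one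
Conditions: PdCl2(PhCN)2 (3 mol %), t‑Bu3P·HBF4 (6 mol %), CuI (2 mol %), i‑Pr2NH, dioxane, rt to 45 °C
Reagents that add atoms: none
Why: In this Sonogashira coupling the bulky electron‑rich phosphine lets zerovalent palladium insert into the electron‑rich aryl bromide near room temperature, and the hindered amine should not attack the flavone.

**Step 9**
Reactants: 13 7‑(benzyloxy)‑5‑methoxy‑2‑(4‑methoxyphenyl)‑8‑{4‑[(trimethylsilyl)ethynyl]phenoxy}‑4H‑chromen‑4‑one
Product: 14 7‑(benzyloxy)‑8‑(4‑ethynylphenoxy)‑5‑methoxy‑2‑(4‑methoxyphenyl)‑4H‑chromen‑4‑one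
Conditions: K2CO3 (cat.), MeOH/THF, rt
Reagents that add atoms: none
Why: Protiodesilylation of the alkynylsilane by catalytic methoxide is fast at room temperature, where the flavone and all ethers are inert.

**Step 10**
Reactants: 15 3,5‑bis(benzyloxy)phenol
Product: 16 3,5‑bis(benzyloxy)‑2‑iodophenol
Conditions: I2 (1.0 equiv), NaHCO3, THF/H2O, 0 °C
Reagents that add atoms: iodine, II
Why: Electrophilic aromatic iodination of the phenoxide should favour the two equivalent positions ortho to the hydroxyl, which are less crowded than the position between the two benzyloxy groups, and one equivalent at 0 °C limits di‑iodination.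

**Step 11**
Reactants: 14 7‑(benzyloxy)‑8‑(4‑ethynylphenoxy)‑5‑methoxy‑2‑(4‑methoxyphenyl)‑4H‑chromen‑4‑one; 16 3,5‑bis(benzyloxy)‑2‑iodophenol; 17 carbon monoxide
Product: 20 7‑(benzyloxy)‑8‑{4‑[5,7‑bis(benzyloxy)‑4‑oxo‑4H‑chromen‑2‑yl]phenoxy}‑5‑methoxy‑2‑(4‑methoxyphenyl)‑4H‑chromen‑4‑one (protected biflavone), via hydroxyaryl ynone 18 (not isolated), via diethylamino enone 19 (not isolated)
Conditions: PdCl2(PPh3)2 (5 mol %), CO (5 bar), Et2NH/DMF (1:4), 80 °C
Reagents that add atoms: none
Why: Zerovalent palladium, formed in situ from PdCl2(PPh3)2, inserts into the C–I bond of 16, CO inserts into the crowded, electron‑rich aryl–palladium bond faster than the alkyne can be transferred, and the aroyl divalent palladium species is alkynylated by 14 and reductively eliminates to ynone 18, which creates C4–C4a and C4–C3. Et2NH then adds to the ynone to give enaminone 19, and the ortho phenol attacks the amine‑bearing carbon and expels Et2NH, which creates O1–C2. The closest known reaction type is the palladium‑catalysed carbonylative Sonogashira annulation of 2‑iodophenols with terminal arylacetylenes and CO in a secondary amine, which gives flavones. Ring C of flavone 2 closes by a 6‑endo‑trig addition–elimination on the enaminone, and no stereocentre is formed. The selectivity needed is six‑membered flavone over five‑membered aurone closure and carbonylative over direct coupling; the first is secured by the amine, which turns the ynone into an enaminone that can only close at its β‑carbon, the second by CO pressure together with the two ortho substituents and three donor oxygens of the aryl palladium species. Flavone 1 is safe because its C5 oxygen is a methyl ether, so even a reversible amine addition to its pyranone could only re‑close to the same ring.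

**Step 12**
Reactants: 20 protected biflavone
Product: 21 8‑[4‑(5,7‑dihydroxy‑4‑oxo‑4H‑chromen‑2‑yl)phenoxy]‑5,7‑dihydroxy‑2‑(4‑methoxyphenyl)‑4H‑chromen‑4‑one (target)
Conditions: BCl3 (excess), C6HMe5, CH2Cl2, −78 °C to rt; then H2O
Reagents that add atoms: none
Why: In this Lewis acid ether cleavage BCl3 should ionise the three benzyl ethers at low temperature, with pentamethylbenzene trapping the benzyl cations so the phloroglucinol rings are not C‑benzylated, and on warming remove the methyl ether chelated to the C4 carbonyl, while the unchelated 4‑methoxyphenyl ether and the diaryl ether are not activated and the anhydrous medium gives no opening for Wessely–Moser isomerisation.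

**Compound list**

1 | 2,6‑dihydroxy‑4‑methoxybenzaldehyde | COc1cc(O)c(C=O)c(O)c1 | starting material
2 | 2,6‑bis(benzyloxy)‑4‑methoxybenzaldehyde | COc1cc(OCc2ccccc2)c(C=O)c(OCc2ccccc2)c1 | intermediate
3 | 2,6‑bis(benzyloxy)‑4‑methoxyphenyl formate (not isolated) | COc1cc(OCc2ccccc2)c(OC=O)c(OCc2ccccc2)c1 | intermediate
4 | 2,6‑bis(benzyloxy)‑4‑methoxyphenol | COc1cc(OCc2ccccc2)c(O)c(OCc2ccccc2)c1 | intermediate
5 | 4‑bromophenylboronic acid | OB(O)c1ccc(Br)cc1 | starting material
6 | 1,3‑bis(benzyloxy)‑2‑(4‑bromophenoxy)‑5‑methoxybenzene | COc1cc(OCc2ccccc2)c(Oc2ccc(Br)cc2)c(OCc2ccccc2)c1 | intermediate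
7 | 1‑[2,4‑bis(benzyloxy)‑3‑(4‑bromophenoxy)‑6‑methoxyphenyl]ethan‑1‑one | CC(=O)c1c(OC)cc(OCc2ccccc2)c(Oc2ccc(Br)cc2)c1OCc1ccccc1 | intermediate
8 | 1‑[4‑(benzyloxy)‑3‑(4‑bromophenoxy)‑2‑hydroxy‑6‑methoxyphenyl]ethan‑1‑one | CC(=O)c1c(OC)cc(OCc2ccccc2)c(Oc2ccc(Br)cc2)c1O | intermediate
9 | 4‑methoxybenzoyl chloride | COc1ccc(C(Cl)=O)cc1 | starting material
10 | 1‑[4‑(benzyloxy)‑3‑(4‑bromophenoxy)‑2‑hydroxy‑6‑methoxyphenyl]‑3‑(4‑methoxyphenyl)propane‑1,3‑dione (drawn as the diketo tautomer) | COc1ccc(C(=O)CC(=O)c2c(OC)cc(OCc3ccccc3)c(Oc3ccc(Br)cc3)c2O)cc1 | intermediate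
11 | 7‑(benzyloxy)‑8‑(4‑bromophenoxy)‑5‑methoxy‑2‑(4‑methoxyphenyl)‑4H‑chromen‑4‑one | COc1ccc(-c2cc(=O)c3c(OC)cc(OCc4ccccc4)c(Oc4ccc(Br)cc4)c3o2)cc1 | intermediate
12 | ethynyltrimethylsilane | C#C[Si](C)(C)C | starting material
13 | 7‑(benzyloxy)‑5‑methoxy‑2‑(4‑methoxyphenyl)‑8‑{4‑[(trimethylsilyl)ethynyl]phenoxy}‑4H‑chromen‑4‑one | COc1ccc(-c2cc(=O)c3c(OC)cc(OCc4ccccc4)c(Oc4ccc(C#C[Si](C)(C)C)cc4)c3o2)cc1 | intermediate
14 | 7‑(benzyloxy)‑8‑(4‑ethynylphenoxy)‑5‑methoxy‑2‑(4‑methoxyphenyl)‑4H‑chromen‑4‑one | C#Cc1ccc(Oc2c(OCc3ccccc3)cc(OC)c3c(=O)cc(-c4ccc(OC)cc4)oc23)cc1 | intermediate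
15 | 3,5‑bis(benzyloxy)phenol | Oc1cc(OCc2ccccc2)cc(OCc2ccccc2)c1 | starting material
16 | 3,5‑bis(benzyloxy)‑2‑iodophenol | Oc1cc(OCc2ccccc2)cc(OCc2ccccc2)c1I | intermediate
17 | carbon monoxide | [C-]#[O+] | starting material
18 | 7‑(benzyloxy)‑8‑(4‑{3‑[2,4‑bis(benzyloxy)‑6‑hydroxyphenyl]‑3‑oxoprop‑1‑yn‑1‑yl}phenoxy)‑5‑methoxy‑2‑(4‑methoxyphenyl)‑4H‑chromen‑4‑one (ynone, not isolated) | COc1ccc(-c2cc(=O)c3c(OC)cc(OCc4ccccc4)c(Oc4ccc(C#CC(=O)c5c(O)cc(OCc6ccccc6)cc5OCc5ccccc5)cc4)c3o2)cc1 | intermediate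
19 | 7‑(benzyloxy)‑8‑(4‑{3‑[2,4‑bis(benzyloxy)‑6‑hydroxyphenyl]‑1‑(diethylamino)‑3‑oxoprop‑1‑en‑1‑yl}phenoxy)‑5‑methoxy‑2‑(4‑methoxyphenyl)‑4H‑chromen‑4‑one (enaminone, not isolated, double‑bond geometry not defined) | COc1ccc(-c2cc(=O)c3c(OC)cc(OCc4ccccc4)c(Oc4ccc(C(=CC(=O)c5c(O)cc(OCc6ccccc6)cc5OCc5ccccc5)N(CC)CC)cc4)c3o2)cc1 | intermediate
20 | 7‑(benzyloxy)‑8‑{4‑[5,7‑bis(benzyloxy)‑4‑oxo‑4H‑chromen‑2‑yl]phenoxy}‑5‑methoxy‑2‑(4‑methoxyphenyl)‑4H‑chromen‑4‑one | COc1ccc(-c2cc(=O)c3c(OC)cc(OCc4ccccc4)c(Oc4ccc(-c5cc(=O)c6c(OCc7ccccc7)cc(OCc7ccccc7)cc6o5)cc4)c3o2)cc1 | intermediate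
21 | 8‑[4‑(5,7‑dihydroxy‑4‑oxo‑4H‑chromen‑2‑yl)phenoxy]‑5,7‑dihydroxy‑2‑(4‑methoxyphenyl)‑4H‑chromen‑4‑one | COc1ccc(-c2cc(=O)c3c(O)cc(O)c(Oc4ccc(-c5cc(=O)c6c(O)cc(O)cc6o5)cc4)c3o2)cc1 | target

Total step count: 12. Longest linear sequence: 11 steps (steps 1–9, 11, 12); step 10 is a one‑step side branch.

**Steps most likely to fail**

Step 11. Direct alkynylation of the aryl palladium species may compete with CO insertion and end in a benzofuran. Et2NH may capture the aroyl palladium species as the diethylamide. The phenoxide may close 5‑exo on the ynone to the aurone. Poor solubility of 14 would slow the alkynylation and favour all three. The fallback separates ketone formation from ring closure. It sets out from 16, which is acetylated (Ac2O, pyridine) to 3,5‑bis(benzyloxy)‑2‑iodophenyl acetate F1. Carbonylative Sonogashira coupling of F1 with 14 under CO with PdCl2(PPh3)2 and Et3N in THF, with no secondary amine and no free phenol, should give 7‑(benzyloxy)‑8‑(4‑{3‑[2‑acetoxy‑4,6‑bis(benzyloxy)phenyl]‑3‑oxoprop‑1‑yn‑1‑yl}phenoxy)‑5‑methoxy‑2‑(4‑methoxyphenyl)‑4H‑chromen‑4‑one F2, which is isolated. Et2NH in EtOH/THF then adds to the ynone, removes the acetate and closes ring C through enaminone 19, and the route is rejoined at 20.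

Step 12. Cleavage of the chelated methyl ether may stall after the benzyl groups are gone. Benzyl cations may be transferred to the electron‑rich rings if trapping is slow. Prolonged warming may begin to remove the 4‑methoxyphenyl methyl group. The fallback uses two different mechanisms in turn. It sets out from 20, and hydrogenolysis (H2, Pd/C, THF/MeOH, rt) removes the three benzyl groups without carbocations to give 8‑[4‑(5,7‑dihydroxy‑4‑oxo‑4H‑chromen‑2‑yl)phenoxy]‑7‑hydroxy‑5‑methoxy‑2‑(4‑methoxyphenyl)‑4H‑chromen‑4‑one F3. Chelation‑controlled demethylation of the C5 methyl ether with AlCl3 in MeCN at 50 °C then gives 21.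

Step 5. The ortho methyl ether may be lost instead of, or along with, the ortho benzyl ether, which would blur the O1/C5 label. The twisted, doubly flanked ketone may also chelate magnesium poorly and react sluggishly. The fallback removes both benzyl groups and puts one back. It sets out from 7, and BCl3 with C6HMe5 in CH2Cl2, held at −78 °C so the methyl ether is not touched, gives 1‑[3‑(4‑bromophenoxy)‑2,4‑dihydroxy‑6‑methoxyphenyl]ethan‑1‑one F4. BnBr (1 equiv), K2CO3, acetone at reflux then benzylates only the 4‑hydroxyl, because the 2‑hydroxyl is hydrogen‑bonded to the ketone and hindered, and the route is rejoined at 8.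

**Further compounds**

F1 | step 11 | 3,5‑bis(benzyloxy)‑2‑iodophenyl acetate | CC(=O)Oc1cc(OCc2ccccc2)cc(OCc2ccccc2)c1I
F2 | step 11 | 7‑(benzyloxy)‑8‑(4‑{3‑[2‑acetoxy‑4,6‑bis(benzyloxy)phenyl]‑3‑oxoprop‑1‑yn‑1‑yl}phenoxy)‑5‑methoxy‑2‑(4‑methoxyphenyl)‑4H‑chromen‑4‑one | COc1ccc(-c2cc(=O)c3c(OC)cc(OCc4ccccc4)c(Oc4ccc(C#CC(=O)c5c(OC(C)=O)cc(OCc6ccccc6)cc5OCc5ccccc5)cc4)c3o2)cc1
F3 | step 12 | 8‑[4‑(5,7‑dihydroxy‑4‑oxo‑4H‑chromen‑2‑yl)phenoxy]‑7‑hydroxy‑5‑methoxy‑2‑(4‑methoxyphenyl)‑4H‑chromen‑4‑one | COc1ccc(-c2cc(=O)c3c(OC)cc(O)c(Oc4ccc(-c5cc(=O)c6c(O)cc(O)cc6o5)cc4)c3o2)cc1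
F4 | step 5 | 1‑[3‑(4‑bromophenoxy)‑2,4‑dihydroxy‑6‑methoxyphenyl]ethan‑1‑one | CC(=O)c1c(OC)cc(O)c(Oc2ccc(Br)cc2)c1O
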